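**Retrosynthetic overview**

- The target is a spiro N,O-ketal. O1' of the naphtho[1,8-bc]furan bridges the spiro carbon C3 of the isoindolinone (= C2') and the peri carbon C8a' of the naphthalene, so the five-membered furan ring O1'–C3–C2a'–C8b'–C8a' can be closed last, at O1'–C8a'.
- Disconnection 1 (O1'–C8a'): racemic 3-hydroxy-3-(naphthalen-1-yl)isoindolin-1-one 12. Its carbinol centre C3 epimerises by hemiaminal/keto amide ring–chain tautomerism, so a chiral Pd(II) catalyst that etherifies the peri C–H bond can convert the whole racemate into the (S)-spiro ketal 13.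
- Disconnection 2 (C3–C2a', then N2–C3): C2-lithiated N-(silyloxyethyl)-3-methoxybenzamide adds to a 2-alkoxy-6-methyl-1-naphthaldehyde, and oxidation closes the hydroxylactam. The isoindolinone ring forms first, the furan ring second.
- Protecting groups: the naphthol is carried as an SEM ether, because an ester beside the hemiaminal alkoxide would be open to O-to-O acyl transfer under the basic key step. The side chain is a TIPS ether, because a free hydroxyethyl group would close an oxazolidine on C3. Both leave with fluoride, without acid.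
- Building blocks: 3-methoxybenzoyl chloride, ethanolamine and 6-bromo-2-naphthol.

Key step: step 8

Remark on numbering: isoindolinone C1 (C=O), N2, C3 (spiro), C4 (OMe); naphthofuran O1', C2' (= C3), C2a', C3' (oxygenated), C7' (methyl), C8a' (oxygen-bearing peri carbon), C8b'.

In step 8, the enantiomer of the amino acid ligand that delivers the (S)-product is meant. The sense of induction cannot be predicted with confidence for this substrate, and is to be established on the first run.

**Step 1**
Reactants: 1 3-methoxybenzoyl chloride; 2 ethanolamine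
Product: 3 N-(2-hydroxyethyl)-3-methoxybenzamide
Conditions: ethanolamine (2.5 equiv), CH2Cl2, 0 °C to rt
Reagents that add atoms: none
Why: N-acylation of the amino alcohol by the acid chloride (amide formation) should be selective because the amine is far more nucleophilic than the hydroxyl group, and the excess amine takes up the HCl.

**Step 2**
Reactants: 3 N-(2-hydroxyethyl)-3-methoxybenzamide
Product: 4 3-methoxy-N-[2-(triisopropylsilyloxy)ethyl]benzamide
Conditions: TIPSCl, imidazole, DMF, rt
Reagents that add atoms: triisopropylsilyl chloride, CC(C)[Si](Cl)(C(C)C)C(C)C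
Why: Imidazole-promoted O-silylation of the primary alcohol gives an ether that should withstand s-BuLi, the oxidant and the carbonate-buffered palladium step.

**Step 3**
Reactants: 5 6-bromo-2-naphthol
Product: 6 6-bromo-2-hydroxy-1-naphthaldehyde
Conditions: MgCl2, Et3N, (CH2O)n, MeCN, reflux; aq. HCl work-up
Reagents that add atoms: paraformaldehyde (formaldehyde), C=O
Why: Magnesium-mediated ortho-formylation of the phenoxide (Casnati–Skattebøl reaction) should go to C1, the reactive ortho position of a 2-naphthol, and leave the bromide untouched.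

**Step 4**
Reactants: 6 6-bromo-2-hydroxy-1-naphthaldehyde
Product: 7 6-bromo-2-{[2-(trimethylsilyl)ethoxy]methoxy}-1-naphthaldehyde
Conditions: SEMCl, i-Pr2NEt, CH2Cl2, 0 °C to rt
Reagents that add atoms: 2-(trimethylsilyl)ethoxymethyl chloride, C[Si](C)(C)CCOCCl
Why: O-alkylation of the acidic naphthol by the chloromethyl ether (acetal protection) gives an ether that tolerates aryllithiums and is later removed by fluoride.

**Step 5**
Reactants: 7 6-bromo-2-{[2-(trimethylsilyl)ethoxy]methoxy}-1-naphthaldehyde
Product: 8 6-methyl-2-{[2-(trimethylsilyl)ethoxy]methoxy}-1-naphthaldehyde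
Conditions: (MeBO)3, Pd(dppf)Cl2 (5 mol %), K2CO3, 1,4-dioxane/H2O, 100 °C
Reagents that add atoms: trimethylboroxine, CB1OB(C)OB(C)O1
Why: Suzuki–Miyaura methylation of the aryl bromide should proceed in the presence of the non-enolisable aldehyde and the SEM acetal.

**Step 6**
Reactants: 4 3-methoxy-N-[2-(triisopropylsilyloxy)ethyl]benzamide; 8 6-methyl-2-{[2-(trimethylsilyl)ethoxy]methoxy}-1-naphthaldehyde
Product: 10 rac-2-[hydroxy(6-methyl-2-{[2-(trimethylsilyl)ethoxy]methoxy}naphthalen-1-yl)methyl]-3-methoxy-N-[2-(triisopropylsilyloxy)ethyl]benzamide, via dilithiated amide 9 (not isolated)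
Conditions: 4 (1.2 equiv), s-BuLi (2.1 equiv per 4), TMEDA, THF, −78 °C; then 8 (1.0 equiv), −78 to −20 °C; aq. NH4Cl, 0 °C
Reagents that add atoms: none
Why: Directed ortho-metalation, in which the lithium amidate and the methoxy group cooperate to place the second lithium at C2 between them, is followed by 1,2-addition of the aryllithium to the aldehyde; the new carbinol centre forms as a racemate and is removed in step 7.

**Step 7**
Reactants: 10 rac-2-[hydroxy(6-methyl-2-{[2-(trimethylsilyl)ethoxy]methoxy}naphthalen-1-yl)methyl]-3-methoxy-N-[2-(triisopropylsilyloxy)ethyl]benzamide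
Product: 12 rac-3-hydroxy-4-methoxy-3-(6-methyl-2-{[2-(trimethylsilyl)ethoxy]methoxy}naphthalen-1-yl)-2-[2-(triisopropylsilyloxy)ethyl]isoindolin-1-one, via keto amide 11 (not isolated)
Conditions: Dess–Martin periodinane, NaHCO3, CH2Cl2, 0 °C to rt
Reagents that add atoms: none
Why: Dess–Martin oxidation of the diaryl carbinol gives the 2-aroylbenzamide, whose secondary amide N–H should add to the ketone (5-exo-trig, ring–chain tautomerism on the side of the hydroxylactam); the hemiaminal centre C3 forms as a racemate.

**Step 8**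
Reactants: 12 rac-3-hydroxy-4-methoxy-3-(6-methyl-2-{[2-(trimethylsilyl)ethoxy]methoxy}naphthalen-1-yl)-2-[2-(triisopropylsilyloxy)ethyl]isoindolin-1-one
Product: 13 (S)-4-methoxy-7'-methyl-3'-{[2-(trimethylsilyl)ethoxy]methoxy}-2-[2-(triisopropylsilyloxy)ethyl]spiro[isoindoline-3,2'-naphtho[1,8-bc]furan]-1-one
Conditions: Pd(OAc)2 (10 mol %), Boc-tert-leucine (20 mol %, using the enantiomer that gives (S)-13), PhI(OAc)2 (1.5 equiv), Li2CO3 (1.5 equiv), C6F6, 80 °C
Reagents that add atoms: none
Why: Proposed new method: the hemiaminal O–H of 12 binds Pd(II) as an alkoxide, the N-acyl amino acid ligand assists concerted metalation–deprotonation at the peri C8a'–H through a six-membered oxapalladacycle, PhI(OAc)2 oxidises this to Pd(IV), and C(aryl)–O reductive elimination forms O1'–C8a'. The closest known reactions are the Pd(II)/PhI(OAc)2 hydroxyl-directed C–H activation/C–O cyclisation of tertiary alcohols to dihydrobenzofurans and the amino-acid-ligand-controlled enantioselective C–H activation/C–O cyclisation; a dynamic kinetic resolution of a hemiaminal in this manifold is not known. The furan ring closes by contraction of the six-membered palladacycle with extrusion of palladium, which gives the five-membered peri-fused ring O1'–C3–C2a'–C8b'–C8a'. The stereocentre C3 is selected, not created: carbonate-mediated ring–chain tautomerism through keto amide 11 interconverts the enantiomers of 12, and the chiral ligand on palladium is expected to cleave the C–H bond of one enantiomer faster, so that the racemate drains into (S)-13, whose N,O-ketal should not reopen in the buffered, non-acidic medium. Site selectivity needs no control, since C3' of the naphthalene carries the SEM ether and C4 of the isoindolinone carries OMe, so the peri C–H is the only bond within reach of the alkoxide-bound metal.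

**Step 9**
Reactants: 13 (S)-4-methoxy-7'-methyl-3'-{[2-(trimethylsilyl)ethoxy]methoxy}-2-[2-(triisopropylsilyloxy)ethyl]spiro[isoindoline-3,2'-naphtho[1,8-bc]furan]-1-one
Product: 15 (S)-3'-hydroxy-2-(2-hydroxyethyl)-4-methoxy-7'-methylspiro[isoindoline-3,2'-naphtho[1,8-bc]furan]-1-one (CNP0434366.2), via SEM-protected alcohol 14 (not isolated)
Conditions: TBAF (6 equiv), THF, rt then 60 °C; aq. NH4Cl
Reagents that add atoms: none
Why: Fluoride-mediated desilylation should cleave the primary TIPS ether at room temperature and, on warming, attack the silicon of the SEM group, which fragments to ethylene and formaldehyde and frees the naphthoxide; no acid is used, so the N,O-ketal and the configuration at C3 should persist.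

**Compound list**

1 | 3-methoxybenzoyl chloride | COc1cccc(C(=O)Cl)c1 | starting material
2 | ethanolamine | NCCO | starting material
3 | N-(2-hydroxyethyl)-3-methoxybenzamide | COc1cccc(C(=O)NCCO)c1 | intermediate
4 | 3-methoxy-N-[2-(triisopropylsilyloxy)ethyl]benzamide | COc1cccc(C(=O)NCCO[Si](C(C)C)(C(C)C)C(C)C)c1 | intermediate
5 | 6-bromo-2-naphthol | Oc1ccc2cc(Br)ccc2c1 | starting material
6 | 6-bromo-2-hydroxy-1-naphthaldehyde | O=Cc1c(O)ccc2cc(Br)ccc12 | intermediate
7 | 6-bromo-2-{[2-(trimethylsilyl)ethoxy]methoxy}-1-naphthaldehyde | O=Cc1c(OCOCC[Si](C)(C)C)ccc2cc(Br)ccc12 | intermediate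
8 | 6-methyl-2-{[2-(trimethylsilyl)ethoxy]methoxy}-1-naphthaldehyde | O=Cc1c(OCOCC[Si](C)(C)C)ccc2cc(C)ccc12 | intermediate
9 | N,2-dilithio-3-methoxy-N-[2-(triisopropylsilyloxy)ethyl]benzamide | COc1cccc(C(=O)N([Li])CCO[Si](C(C)C)(C(C)C)C(C)C)c1[Li] | intermediate (not isolated)
10 | rac-2-[hydroxy(6-methyl-2-{[2-(trimethylsilyl)ethoxy]methoxy}naphthalen-1-yl)methyl]-3-methoxy-N-[2-(triisopropylsilyloxy)ethyl]benzamide | COc1cccc(C(=O)NCCO[Si](C(C)C)(C(C)C)C(C)C)c1C(O)c1c(OCOCC[Si](C)(C)C)ccc2cc(C)ccc12 | intermediate
11 | 3-methoxy-2-(6-methyl-2-{[2-(trimethylsilyl)ethoxy]methoxy}-1-naphthoyl)-N-[2-(triisopropylsilyloxy)ethyl]benzamide (keto amide) | COc1cccc(C(=O)NCCO[Si](C(C)C)(C(C)C)C(C)C)c1C(=O)c1c(OCOCC[Si](C)(C)C)ccc2cc(C)ccc12 | intermediate (not isolated)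
12 | rac-3-hydroxy-4-methoxy-3-(6-methyl-2-{[2-(trimethylsilyl)ethoxy]methoxy}naphthalen-1-yl)-2-[2-(triisopropylsilyloxy)ethyl]isoindolin-1-one | COc1cccc2c1C(O)(c1c(OCOCC[Si](C)(C)C)ccc3cc(C)ccc13)N(CCO[Si](C(C)C)(C(C)C)C(C)C)C2=O | intermediate
13 | (S)-4-methoxy-7'-methyl-3'-{[2-(trimethylsilyl)ethoxy]methoxy}-2-[2-(triisopropylsilyloxy)ethyl]spiro[isoindoline-3,2'-naphtho[1,8-bc]furan]-1-one | COc1cccc2c1[C@]1(Oc3cc(C)cc4ccc(OCOCC[Si](C)(C)C)c1c34)N(CCO[Si](C(C)C)(C(C)C)C(C)C)C2=O | intermediate
14 | (S)-2-(2-hydroxyethyl)-4-methoxy-7'-methyl-3'-{[2-(trimethylsilyl)ethoxy]methoxy}spiro[isoindoline-3,2'-naphtho[1,8-bc]furan]-1-one | COc1cccc2c1[C@]1(Oc3cc(C)cc4ccc(OCOCC[Si](C)(C)C)c1c34)N(CCO)C2=O | intermediate (not isolated)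
15 | (S)-3'-hydroxy-2-(2-hydroxyethyl)-4-methoxy-7'-methylspiro[isoindoline-3,2'-naphtho[1,8-bc]furan]-1-one (CNP0434366.2) | COc1cccc2c1[C@]1(Oc3cc(C)cc4ccc(O)c1c34)N(CCO)C2=O | target

**Step count**

Total: 9 steps. Longest linear sequence: 7 steps (steps 3, 4, 5, 6, 7, 8, 9, from 5).

**Steps most likely to fail**

1. Step 8. The hemiaminal may epimerise more slowly than it cyclises, or the ligand may discriminate poorly between the two enantiomers in the C–H cleavage, so that the spiro ketal forms with low enantiomeric purity. β-Aryl elimination from the palladium alkoxide and oxidation of the electron-rich alkoxynaphthalene by the iodine(III) reagent would also consume material. The fallback sets out from 12 and comes back at 13. Without the chiral ligand, the established hydroxyl-directed cyclisation conditions (Pd(OAc)2, PhI(OAc)2, Li2CO3, C6F6, 100 °C) should give the racemic SEM/TIPS-protected spiro ketal F1. Preparative HPLC on a chiral stationary phase (amylose tris(3,5-dimethylphenylcarbamate), hexane/i-PrOH) would then separate 13 from the (R)-enantiomer of 13 F2, which is set aside.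

2. Step 9. The fluoride-induced fragmentation of the aryl SEM acetal may stall at a temperature the product tolerates. In the hot basic medium the spiro N,O-ketal may also ionise and be captured by the side-chain alkoxide. The fallback sets out from 13 and comes back at 15. It removes the two groups in separate operations with a different first reagent. A chelating Lewis acid (MgBr2·OEt2, Et2O/MeNO2, rt) would cleave the SEM acetal while the TIPS ether still masks the side-chain oxygen, and should give (S)-3'-hydroxy-4-methoxy-7'-methyl-2-[2-(triisopropylsilyloxy)ethyl]spiro[isoindoline-3,2'-naphtho[1,8-bc]furan]-1-one F3. Buffered desilylation (TBAF/AcOH, THF, 0 °C) would then give 15.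

3. Step 6. Deprotonation may be incomplete or misdirected (at C6 or on the side chain), so that the hindered aldehyde meets residual s-BuLi or a wrong aryllithium. The hydroxy amide may also lactonise on work-up. The fallback sets out from 2 and comes back at 9. It replaces deprotonation by halogen–lithium exchange. Commercial 2-bromo-3-methoxybenzoic acid F4 would be activated with CDI (THF, rt) to (2-bromo-3-methoxyphenyl)(1H-imidazol-1-yl)methanone F5 and treated with ethanolamine 2 to give 2-bromo-N-(2-hydroxyethyl)-3-methoxybenzamide F6. TIPSCl/imidazole would convert this into 2-bromo-3-methoxy-N-[2-(triisopropylsilyloxy)ethyl]benzamide F7. Deprotonation of the N–H with MeLi (THF, −78 °C), then bromine–lithium exchange with t-BuLi (2 equiv), would place the lithium at C2 without ambiguity and give 9, which adds to 8 as in step 6.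

**Further compounds**

F1 | step 8 | rac-4-methoxy-7'-methyl-3'-{[2-(trimethylsilyl)ethoxy]methoxy}-2-[2-(triisopropylsilyloxy)ethyl]spiro[isoindoline-3,2'-naphtho[1,8-bc]furan]-1-one | COc1cccc2c1C1(Oc3cc(C)cc4ccc(OCOCC[Si](C)(C)C)c1c34)N(CCO[Si](C(C)C)(C(C)C)C(C)C)C2=O
F2 | step 8 | (R)-4-methoxy-7'-methyl-3'-{[2-(trimethylsilyl)ethoxy]methoxy}-2-[2-(triisopropylsilyloxy)ethyl]spiro[isoindoline-3,2'-naphtho[1,8-bc]furan]-1-one | COc1cccc2c1[C@@]1(Oc3cc(C)cc4ccc(OCOCC[Si](C)(C)C)c1c34)N(CCO[Si](C(C)C)(C(C)C)C(C)C)C2=O
F3 | step 9 | (S)-3'-hydroxy-4-methoxy-7'-methyl-2-[2-(triisopropylsilyloxy)ethyl]spiro[isoindoline-3,2'-naphtho[1,8-bc]furan]-1-one | COc1cccc2c1[C@]1(Oc3cc(C)cc4ccc(O)c1c34)N(CCO[Si](C(C)C)(C(C)C)C(C)C)C2=O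
F4 | step 6 | 2-bromo-3-methoxybenzoic acid | COc1cccc(C(=O)O)c1Br
F5 | step 6 | (2-bromo-3-methoxyphenyl)(1H-imidazol-1-yl)methanone | COc1cccc(C(=O)n2ccnc2)c1Br
F6 | step 6 | 2-bromo-N-(2-hydroxyethyl)-3-methoxybenzamide | COc1cccc(C(=O)NCCO)c1Br
F7 | step 6 | 2-bromo-3-methoxy-N-[2-(triisopropylsilyloxy)ethyl]benzamide | COc1cccc(C(=O)NCCO[Si](C(C)C)(C(C)C)C(C)C)c1Br
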